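34.1% of the substrate gone from the east run by 80.0 min read as single product. I called this the fork share: of the substrate molecules that have left, the part found as single product.

| flask | substrate | coupling partner | remark | time |
|---|---|---|---|---|
| east | 0.058 M | 0.087 M | run made earlier |  |
| south-east | 0.13 M | 0.087 M | run made earlier |  |
| flask | 0.087 M | 0.0870 M |  | 80 min |

| run | time / min | single product / % | tris adduct / % | substrate / % |
|---|---|---|---|---|
| east | 6.00 | 5 | 0 | 94 |
| east | 20.0 | 8 | 0 | 84 |
| east | 30.0 | 7 | 1 | 75 |
| east | 50.0 | 11 | 2 | 65 |
| east | 80.0 | 15 | 0 | 56 |
| east | 90.0 | 17 | 1 | 55 |
| south-east | 8.00 | 1 | 0 | 93 |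
| south-east | 12.0 | 5 | 0 | 91 |
| south-east | 20.0 | 7 | 0 | 83 |
| south-east | 40.0 | 9 | 0 | 73 |
| south-east | 60.0 | 12 | 2 | 66 |
| south-east | 90.0 | 15 | 0 | 58 |

(standard deviation of a reading: 1.5 percentage points)

- in percentages every species weighs as the substrate in it: one self-condensation product counts as two
- what may be going on: substrate + coupling partner -> single product + by-product; coupling partner + single product -> double product + by-product; coupling partner + double product -> tris adduct + by-product; coupling partner + tris adduct -> tetra adduct + by-product; substrate <-> dormant form; 2 substrate -> self-condensation product

1. equivalents of coupling partner to substrate, everything else as given, that leave most single product at 80 min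
2. the amount of single product then, in percent of the substrate charged
3. the amount of single product with the amounts as given

I read the two runs against each other. At 20.0 min the substrate column gave 84% in the east run and 83% in the south-east run, though the south-east run held 2.24 times the substrate, so at fixed partner the loss looked pseudo-first-order in substrate. The south-east run's fork share read 35.7% at 90.0 min. The tris adduct column showed 2% at 50.0 min against a scatter of 1.5 percentage points, so it gave me no price for over-reaction, and I committed to no optimum of my own.

The flask had the same 0.0870 M of coupling partner, with its 0.087 M of substrate between the two runs. I took the mean fork share times the east run's loss of 44.0% by 80.0 min, assumed for the flask too, which gave my estimate of 15.4% single product.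

The forecast said 15%, and 38% at 5 equiv, arguing that “More partner outruns dormancy”.

    substrate + coupling partner → single product + by-product (k = 2.40 L mol⁻¹ h⁻¹)
    coupling partner + single product → double product + by-product (k = 5.00 L mol⁻¹ h⁻¹)
    coupling partner + double product → tris adduct + by-product (k = 6.80 L mol⁻¹ h⁻¹)
    coupling partner + tris adduct → tetra adduct + by-product (k = 1.00 L mol⁻¹ h⁻¹)
    substrate ⇌ dormant form (K = 0.490, k = 0.390 h⁻¹)
    2 substrate → self-condensation product (k = 0.00180 L mol⁻¹ h⁻¹)

The flask gave 14.1% single product at 80 min; the best charge, 2.83 equiv, gave 20.5%, which is 18 points below the forecast. At the start of the flask, substrate entered the dormant form 1.9 times as fast as it coupled, counting the forward step alone. The flask's fork share was 34.2%. A neighbour charged with 0.035 M of coupling partner had a lower fork share at 80 min than the flask: 7.14% single product from 32.7% of substrate gone, or 21.8%.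

The numbers in the tables are simulated with made-up constants, noise included.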